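## The problem

The target is a biflavanone in which C3 of a 5,7,3',4'-tetrahydroxyflavanone (unit 1; rings A, B, C) is bonded to C8'' of (2S)-naringenin (unit 2; rings D, E, F). A fully substituted phloroglucinol ring D therefore sits on a stereogenic sp3 carbon. In unit 1 the aryl groups on C2 and C3 are cis (2R,3R), the less stable arrangement. C3–H is alpha to the C4 carbonyl and benzylic to ring D, so any acid or base that enolizes C4 would give the trans epimer. C2 is adjacent to C3 and can control it, but C2'' lies beyond ring D, five bonds from C3, and needs its own reagent control. Ring D must be differentiated: the oxygen at C8a'' closes ring F, and the acyl carbon C4'' must enter at C4a'', not at C6''. Seven phenols (one catechol), two benzylic ring ethers (C2, C2'') and two base-labile flavanone rings limit the end of the synthesis to neutral oxidation and hydrogenolysis. The feature that allows ring C to be closed late is that C2 is bonded to O1 and benzylic to ring B, whose C4' oxygen is para. With a C3=C4 double bond in place, a cation at C2 is delocalized through C4 into ring A (O1, C5–O, C7–O). This is a vinylogous ortho-quinone methide with O1 next to C2, so O1–C2 can be formed under a chiral counter-anion.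

## Retrosynthesis

**25 ⇒ 24 ⇒ 23.** No skeletal bond is cut. The seven phenols are masked as benzyl ethers (24) and the C4 carbonyl is traced back to the alcohol 23. Carrying the ketone earlier would expose C3 to epimerization in every step, and methyl ethers would need a Lewis acid at the end. With C4 as an alcohol the only epimerizable centre appears in the last two steps. The forward steps (buffered Dess–Martin oxidation, hydrogenolysis) must stay neutral.

**23 ⇒ 22 ⇒ 20 + 21.** Ring F is opened at O1''–C2'' (oxa-Michael), and the enone C2''=C3'' is cut by a Claisen–Schmidt condensation. Cutting at C4''–C4a'' instead (Friedel–Crafts acylation) would need acid and could not tell ring D from ring A. Unit 2 shrinks to an acetyl group and a free phenol on ring D (20) plus commercial 4-(benzyloxy)benzaldehyde 21. The forward closure must set C2'' by catalyst control.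

**20 ⇒ 19 ⇒ 17.** The aryl–acyl bond C4a''–C4'' is cut. The acetyl group comes from an aryllithium made from bromide 17 by halogen–lithium exchange. Deprotonative lithiation or electrophilic acylation at this stage would have to choose among C6''–H, C6–H and C8–H in the presence of six benzyl ethers; the exchange is site-specific. The SEM ether (C8a''–O) and TBS ether (C4–O) are removed together by fluoride before the enone exists, so no phenoxide meets an enone without a chiral catalyst.

**17 ⇒ 16 ⇒ 14.** C3–H and C4–O are removed to give the C3=C4 alkene of chromene 14. Hydroboration is preferred to reduction of a chromone because it stops at the alcohol level and adds anti to ring B, giving the cis-2,3 relationship. Two stereocentres disappear and only C2 remains. Boron must go to C4 (as with isoflav-3-enes), on the face opposite ring B.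

**14 ⇒ 13 (key).** The O1–C2 bond is cut. The alternatives are to add ring B to a benzopyrylium ion (C2–C1' cut) or to arylate C3. The O1–C2 cut uses the natural polarity: a phenol nucleophile and a doubly stabilized allylic/benzylic cation. The carbinol centre of 13 is lost on ionization, so it need not be controlled. The precursor is an open-chain (Z)-allylic alcohol, racemic at the carbinol. The forward step needs enantioface control at C2.

**13 ⇒ 10 + 11; 10 ⇒ 9.** The C2–C1' bond is cut (Grignard reagent from bromide 11 added to lactol 10), and 10 comes from coumarin 9 by partial reduction. The lactone ring fixes the Z geometry, which an olefination of a trisubstituted alkene would not. Coumarin 9 is flat and stable. The reduction must stop at the lactol and the addition must be 1,2.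

**9 ⇒ 2 + 8.** C3=C4 and the lactone C–O bond are cut by a Perkin–Oglialoro condensation of salicylaldehyde 2 with arylacetic acid 8. A Suzuki coupling of a 3-halocoumarin was set aside: 2,6-dialkoxyarylboron reagents protodeboronate, and the bromine on ring D would compete. Two monocyclic pieces result.

**8 ⇒ 7 ⇒ 5 ⇒ 3 ⇒ 1; 2 ⇒ 1.** Both substituents of ring D flank the SEM-protected oxygen. They are introduced by two acetal-directed lithiations of 3 (oxirane, then a bromine donor), and the alcohol 7 is oxidized to the acid. Electrophilic substitution would give ortho/para mixtures. Aldehyde 2 comes from the same phenol 1 by magnesium-mediated ortho-formylation, so rings A and D share one commercial starting material.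

## Roads not taken

**Alternative 1:** Ring A is cut at C4a–C8a, C5–C6 and C7–C8. Forward, [Rh(cod)2]BF4 with BINAP (a monovalent rhodium catalyst) would join two alkynes tethered through O1–C2–C3–C4 with an external alkoxyacetylene, closing rings A and C together to give the silyl ether A1.
- Merits: ring A is assembled late under neutral conditions, no acid-labile allylic alcohol is handled, and C4 arrives at the alcohol level with C2 and C3 already fixed, so no hydroboration is needed.
- Weak points: C2, C3 and C4, including the cis-diaryl pair, must be set first on an open chain. An ynol ether on a secondary benzylic oxygen is fragile. The external alkyne can insert in either orientation (oxygen at C7 or C6). The chiral ligand has no stereocentre to create.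
- Comparison: A1 corresponds to 17 without the bromine, so ring D would still have to be acylated in competition with ring A. Alternative 1 is better in avoiding the sensitive diol 13. The chosen plan buys its aromatic rings and sets C2 catalytically and C3 from C2.

**Alternative 2:** The C2–C3 bond is cut. Forward, a carbenoid at C3 (from a diazo group between the C4 carbonyl and ring D) on Rh2(S-PTTL)4 (a divalent rhodium carboxylate) would insert into a C–H bond of the O1–CH2–ring B group, giving the protected target A2.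
- Merits: both centres of unit 1 are formed in one step at the final oxidation level. Unit 2 is made separately, with ring D regiochemistry settled on a small molecule. Only deprotection remains.
- Weak points: a six-membered ring by 1,6-insertion is less favoured than the usual 1,5-mode. Oxonium ylide formation at O1 and attack on neighbouring arenes compete. The diazo ketone lies next to a 2,6-disubstituted ring and must be made in the presence of the second ketone. The cis ketone is epimerizable from the moment it forms and must survive desilylation and hydrogenolysis.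
- Comparison: alternative 2 is clearly shorter and more convergent after its key step. The chosen plan has a ring closure that follows a documented acid-catalysed pattern favoured by the substrate electronics, and C3 cannot epimerize until the second-last step.

**Alternative 3:** O1–C2 and C3–C8'' are cut. Forward, an arylpalladium species from a ring D iodide (Pd(OAc)2, a divalent palladium precatalyst, SPhos, K3PO4; zerovalent palladium in the cycle) would activate an ortho-hydroxyaryl ynone; 6-endo attack of the phenol and reductive elimination would give chromone A3.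
- Merits: it is the most convergent entry to the skeleton, from flat, robust fragments, and forms the same O1–C2 bond as the chosen plan together with C3–C8''.
- Weak points: A3 has no stereocentre. C2 and C3 would have to come from an enantioselective cis reduction of a tetrasubstituted, electron-rich chromone flanked by a di-ortho-substituted aryl group. That reduction would meet the benzyl ethers and deliver the epimerizable cis ketone directly. 5-exo closure (aurone) and the hindered reductive elimination are further risks.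
- Comparison: alternative 3 needs fewer steps to the skeleton. In the chosen plan the ring closure itself creates C2, and C3 follows by substrate control.

Key step: step 9

Abbreviations: Bn = benzyl; SEM = [2-(trimethylsilyl)ethoxy]methyl; TBS = tert-butyldimethylsilyl.

Assumption: the (R)-phosphoramide is taken to give (S)-14; if this sense is reversed, the enantiomeric catalyst is used with no other change. For the thiourea, whichever pseudoenantiomer gives the (S) centre at C2'' is meant.

## Route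

Step 1
Reactants: 1 3,5-bis(benzyloxy)phenol
Product: 2 4,6-bis(benzyloxy)-2-hydroxybenzaldehyde
Conditions: MgCl2, Et3N, (CH2O)n, MeCN, reflux
Reagents that add atoms: paraformaldehyde (formaldehyde), C=O
Why: Casnati–Skattebøl ortho-formylation: the magnesium phenoxide delivers formaldehyde only to the ortho carbon and a second equivalent oxidizes the benzylic alkoxide, so the aldehyde enters between OH and OBn and not para.

Step 2
Reactants: 1 3,5-bis(benzyloxy)phenol
Product: 3 1,3-bis(benzyloxy)-5-(SEM-oxy)benzene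
Conditions: SEMCl, i-Pr2NEt, CH2Cl2, 0 °C → rt
Reagents that add atoms: 2-(trimethylsilyl)ethoxymethyl chloride, C[Si](C)(C)CCOCCl
Why: O-alkylation of the phenol with a chloromethyl ether; the SEM acetal tolerates organolithiums, hydride, Grignard reagents and the acid of step 9, and it is a chelating director for lithiation.

Step 3
Reactants: 3 1,3-bis(benzyloxy)-5-(SEM-oxy)benzene
Product: 5 2-[2,4-bis(benzyloxy)-6-(SEM-oxy)phenyl]ethan-1-ol, via aryllithium 4 (not isolated)
Conditions: n-BuLi, THF, 0 °C; then oxirane, −78 °C → rt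
Reagents that add atoms: oxirane, C1CO1
Why: Directed ortho-metalation: the acetal oxygens chelate lithium, so one of the two equivalent carbons between OSEM and OBn should be deprotonated in preference to the carbon between two benzyloxy groups; the aryllithium then opens oxirane.

Step 4
Reactants: 5 2-[2,4-bis(benzyloxy)-6-(SEM-oxy)phenyl]ethan-1-ol
Product: 7 2-[4,6-bis(benzyloxy)-3-bromo-2-(SEM-oxy)phenyl]ethan-1-ol, via dilithio species 6 (not isolated)
Conditions: n-BuLi (2.2 equiv), THF, 0 °C; then BrCl2C–CCl2Br, −78 °C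
Reagents that add atoms: 1,2-dibromo-1,1,2,2-tetrachloroethane, BrC(Cl)(Cl)C(Cl)(Cl)Br
Why: Second directed ortho-metalation on the lithium alkoxide; only one hydrogen is left next to OSEM, and the aryllithium takes bromine from the dibromide with loss of tetrachloroethene.

Step 5
Reactants: 7 2-[4,6-bis(benzyloxy)-3-bromo-2-(SEM-oxy)phenyl]ethan-1-ol
Product: 8 2-[4,6-bis(benzyloxy)-3-bromo-2-(SEM-oxy)phenyl]acetic acid
Conditions: TEMPO (cat.), PhI(OAc)2, MeCN–H2O, rt
Reagents that add atoms: water, O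
Why: Oxoammonium (TEMPO) oxidation of a primary alcohol through the aldehyde hydrate to the carboxylic acid; near-neutral, so the SEM acetal, aryl bromide and benzyl ethers should be untouched.

Step 6
Reactants: 2 4,6-bis(benzyloxy)-2-hydroxybenzaldehyde; 8 2-[4,6-bis(benzyloxy)-3-bromo-2-(SEM-oxy)phenyl]acetic acid
Product: 9 5,7-bis(benzyloxy)-3-[4,6-bis(benzyloxy)-3-bromo-2-(SEM-oxy)phenyl]-2H-chromen-2-one
Conditions: Ac2O, Et3N, 110 °C
Reagents that add atoms: none
Why: Perkin–Oglialoro condensation: the enolate of the mixed anhydride adds to the aldehyde, and elimination with lactonization gives the 3-arylcoumarin, whose ring fixes ring A and C2 cis across C3=C4.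

Step 7
Reactants: 9 5,7-bis(benzyloxy)-3-[4,6-bis(benzyloxy)-3-bromo-2-(SEM-oxy)phenyl]-2H-chromen-2-one
Product: 10 5,7-bis(benzyloxy)-3-[4,6-bis(benzyloxy)-3-bromo-2-(SEM-oxy)phenyl]-2H-chromen-2-ol (racemic lactol)
Conditions: i-Bu2AlH, CH2Cl2, −78 °C; aq. potassium sodium tartrate (KNaC4H4O6)
Reagents that add atoms: none
Why: Partial reduction of a lactone with i-Bu2AlH; the tetrahedral aluminate persists at −78 °C and should give the lactol on work-up.

Step 8
Reactants: 10 5,7-bis(benzyloxy)-3-[4,6-bis(benzyloxy)-3-bromo-2-(SEM-oxy)phenyl]-2H-chromen-2-ol; 11 4-bromo-1,2-bis(benzyloxy)benzene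
Product: 13 3,5-bis(benzyloxy)-2-[(1Z)-2-[4,6-bis(benzyloxy)-3-bromo-2-(SEM-oxy)phenyl]-3-[3,4-bis(benzyloxy)phenyl]-3-hydroxyprop-1-en-1-yl]phenol (racemic at the carbinol carbon), via Grignard reagent 12 (not isolated)
Conditions: 11, Mg, THF; then 10, THF, −40 → 0 °C; aq. NaH2PO4/Na2HPO4 (pH 7)
Reagents that add atoms: none
Why: Grignard addition to a lactol through its ring-opened (Z)-hydroxy-enal (the first equivalent deprotonates); 1,2-addition keeps the Z geometry, and the aryl bromide on ring D does not exchange with an arylmagnesium halide.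

Step 9
Reactants: 13 3,5-bis(benzyloxy)-2-[(1Z)-2-[4,6-bis(benzyloxy)-3-bromo-2-(SEM-oxy)phenyl]-3-[3,4-bis(benzyloxy)phenyl]-3-hydroxyprop-1-en-1-yl]phenol
Product: 14 (2S)-5,7-bis(benzyloxy)-2-[3,4-bis(benzyloxy)phenyl]-3-[4,6-bis(benzyloxy)-3-bromo-2-(SEM-oxy)phenyl]-2H-chromene
Conditions: (R)-3,3'-bis(2,4,6-triisopropylphenyl)-BINOL N-triflyl phosphoramide (5 mol%), toluene, −78 °C, dark; Et3N quench
Reagents that add atoms: none
Why: The phosphoramide protonates the carbinol hydroxyl and water leaves to give an allyl cation C2–C3–C4 stabilized by ring B (para oxygen) and, through C4, by ring A, that is, the protonated form of a vinylogous ortho-quinone methide paired with the chiral phosphoramide anion. The closest known reaction type is the chiral N-triflyl phosphoramide-catalysed intramolecular allylic substitution of 2-(3-aryl-3-hydroxyprop-1-enyl)phenols to 2-aryl-2H-chromenes. Ring C closes by attack of O1 on the C2 terminus, formally 6-endo with respect to the allyl cation and equivalent to an oxa-6π electrocyclization of the quinone methide. The new centre C2 is controlled by the counter-anion, which shields one face of the planar C2 terminus while hydrogen-bonded to the phenol; both enantiomers of 13 give the same ion, so the carbinol configuration is irrelevant. The step needs enantioface selectivity at C2 and site selectivity for O1: the Z geometry from coumarin 9 places O1 next to C2, the SEM group keeps the ring D oxygen from closing a five-membered ring, and the bromide and benzyl ethers are inert. Low temperature, an apolar solvent and exclusion of light and stray acid should keep the ion pair tight and prevent re-ionization or electrocyclic opening of 14, in which C3 is sp2 and nothing can epimerize.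

Step 10
Reactants: 14 (2S)-5,7-bis(benzyloxy)-2-[3,4-bis(benzyloxy)phenyl]-3-[4,6-bis(benzyloxy)-3-bromo-2-(SEM-oxy)phenyl]-2H-chromene
Product: 16 (2R,3S,4S)-5,7-bis(benzyloxy)-2-[3,4-bis(benzyloxy)phenyl]-3-[4,6-bis(benzyloxy)-3-bromo-2-(SEM-oxy)phenyl]chroman-4-ol (2,3-cis and 3,4-trans), via C4 alkylborane 15 (not isolated)
Conditions: BH3·THF, THF, 0 °C → rt; then NaOH, H2O2, 0 °C
Reagents that add atoms: hydrogen peroxide, OO; borane–THF, B.C1CCOC1 (boron stays only in 15)
Why: Hydroboration–oxidation of a 3-aryl-2H-chromene: boron goes to the less substituted C4 as with isoflav-3-enes and hydrogen to C3, syn and on the face opposite the C2 aryl group; oxidation with retention should give the 2,3-cis alcohol, so C3 is set by substrate control from C2.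

Step 11
Reactants: 16 (2R,3S,4S)-5,7-bis(benzyloxy)-2-[3,4-bis(benzyloxy)phenyl]-3-[4,6-bis(benzyloxy)-3-bromo-2-(SEM-oxy)phenyl]chroman-4-ol
Product: 17 (2R,3R,4S)-5,7-bis(benzyloxy)-2-[3,4-bis(benzyloxy)phenyl]-3-[4,6-bis(benzyloxy)-3-bromo-2-(SEM-oxy)phenyl]-4-(TBS-oxy)chromane
Conditions: TBSOTf, 2,6-lutidine, CH2Cl2, −78 → 0 °C
Reagents that add atoms: tert-butyldimethylsilyl trifluoromethanesulfonate, CC(C)(C)[Si](C)(C)OS(=O)(=O)C(F)(F)F
Why: Silylation of a hindered secondary alcohol with a silyl triflate and a hindered base; the ether keeps an alkoxide out of the organolithium step and leaves later together with SEM (the C3 descriptor changes by priority only).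

Step 12
Reactants: 17 (2R,3R,4S)-5,7-bis(benzyloxy)-2-[3,4-bis(benzyloxy)phenyl]-3-[4,6-bis(benzyloxy)-3-bromo-2-(SEM-oxy)phenyl]-4-(TBS-oxy)chromane
Product: 19 1-{4,6-bis(benzyloxy)-3-[(2R,3R,4S)-5,7-bis(benzyloxy)-2-[3,4-bis(benzyloxy)phenyl]-4-(TBS-oxy)chroman-3-yl]-2-(SEM-oxy)phenyl}ethan-1-one, via aryllithium 18 (not isolated)
Conditions: t-BuLi (2.1 equiv), THF, −78 °C; then MeC(O)N(OMe)Me, −78 → −20 °C
Reagents that add atoms: N-methoxy-N-methylacetamide, CC(=O)N(C)OC
Why: Bromine–lithium exchange is faster at −78 °C than any deprotonation and is site-specific (the second equivalent destroys t-BuBr); Weinreb acylation gives a chelated tetrahedral adduct that releases the ketone only on work-up.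

Step 13
Reactants: 19 1-{4,6-bis(benzyloxy)-3-[(2R,3R,4S)-5,7-bis(benzyloxy)-2-[3,4-bis(benzyloxy)phenyl]-4-(TBS-oxy)chroman-3-yl]-2-(SEM-oxy)phenyl}ethan-1-one
Product: 20 1-{4,6-bis(benzyloxy)-3-[(2R,3S,4S)-5,7-bis(benzyloxy)-2-[3,4-bis(benzyloxy)phenyl]-4-hydroxychroman-3-yl]-2-hydroxyphenyl}ethan-1-one
Conditions: Bu4NF, THF–DMPU, 60 °C
Reagents that add atoms: none
Why: Fluoride attacks silicon: the aryl SEM ether fragments to ethene, formaldehyde and phenoxide and the TBS ether is cleaved in the same operation; this is done before an enone exists, so the phenoxide cannot cyclize without stereocontrol.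

Step 14
Reactants: 20 1-{4,6-bis(benzyloxy)-3-[(2R,3S,4S)-5,7-bis(benzyloxy)-2-[3,4-bis(benzyloxy)phenyl]-4-hydroxychroman-3-yl]-2-hydroxyphenyl}ethan-1-one; 21 4-(benzyloxy)benzaldehyde
Product: 22 (2E)-1-{4,6-bis(benzyloxy)-3-[(2R,3S,4S)-5,7-bis(benzyloxy)-2-[3,4-bis(benzyloxy)phenyl]-4-hydroxychroman-3-yl]-2-hydroxyphenyl}-3-[4-(benzyloxy)phenyl]prop-2-en-1-one
Conditions: KOH, EtOH–H2O, rt; neutralization to pH 6 at 0 °C
Reagents that add atoms: none
Why: Claisen–Schmidt condensation; in strong base the 2'-hydroxychalcone is held as its conjugated phenoxide and should be isolated as the (E)-enone, and unit 1 has no enolizable centre at this stage.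

Step 15
Reactants: 22 (2E)-1-{4,6-bis(benzyloxy)-3-[(2R,3S,4S)-5,7-bis(benzyloxy)-2-[3,4-bis(benzyloxy)phenyl]-4-hydroxychroman-3-yl]-2-hydroxyphenyl}-3-[4-(benzyloxy)phenyl]prop-2-en-1-one
Product: 23 (2S)-5,7-bis(benzyloxy)-2-[4-(benzyloxy)phenyl]-8-[(2R,3S,4S)-5,7-bis(benzyloxy)-2-[3,4-bis(benzyloxy)phenyl]-4-hydroxychroman-3-yl]chroman-4-one
Conditions: quinidine- or quinine-derived 3,5-bis(trifluoromethyl)phenyl thiourea (20 mol%; the pseudoenantiomer that gives the (S) centre at C2''), toluene, rt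
Reagents that add atoms: none
Why: Organocatalytic enantioselective intramolecular oxa-Michael addition of a 2'-hydroxychalcone: the quinuclidine activates the phenol and the thiourea binds the enone carbonyl, so one face of the beta carbon is attacked and C2'' is set by the catalyst; the C2'' epimers are diastereomers and the minor one can be removed by chromatography.

Step 16
Reactants: 23 (2S)-5,7-bis(benzyloxy)-2-[4-(benzyloxy)phenyl]-8-[(2R,3S,4S)-5,7-bis(benzyloxy)-2-[3,4-bis(benzyloxy)phenyl]-4-hydroxychroman-3-yl]chroman-4-one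
Product: 24 (2S)-5,7-bis(benzyloxy)-2-[4-(benzyloxy)phenyl]-8-[(2R,3R)-5,7-bis(benzyloxy)-2-[3,4-bis(benzyloxy)phenyl]-4-oxochroman-3-yl]chroman-4-one
Conditions: Dess–Martin periodinane, NaHCO3, CH2Cl2, 0 °C → rt
Reagents that add atoms: none
Why: Dess–Martin oxidation of the benzylic secondary alcohol under bicarbonate buffer, without acid or base strong enough to enolize the new ketone, so the cis relationship at C2/C3 should be kept.

Step 17
Reactants: 24 (2S)-5,7-bis(benzyloxy)-2-[4-(benzyloxy)phenyl]-8-[(2R,3R)-5,7-bis(benzyloxy)-2-[3,4-bis(benzyloxy)phenyl]-4-oxochroman-3-yl]chroman-4-one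
Product: 25 (2S)-8-[(2R,3R)-2-(3,4-dihydroxyphenyl)-5,7-dihydroxy-4-oxochroman-3-yl]-5,7-dihydroxy-2-(4-hydroxyphenyl)chroman-4-one (CNP0105436.1)
Conditions: H2 (1 atm), 10% Pd/C, EtOAc–MeOH, rt
Reagents that add atoms: none
Why: Catalytic hydrogenolysis of the seven benzyl ethers under neutral conditions; no stereocentre is touched and no acid or base is present to epimerize C3 or open a flavanone ring.

## Compound list

1 | 3,5-bis(benzyloxy)phenol | Oc1cc(OCc2ccccc2)cc(OCc2ccccc2)c1 | starting material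
2 | 4,6-bis(benzyloxy)-2-hydroxybenzaldehyde | O=Cc1c(O)cc(OCc2ccccc2)cc1OCc1ccccc1 | intermediate
3 | 1,3-bis(benzyloxy)-5-(SEM-oxy)benzene | C[Si](C)(C)CCOCOc1cc(OCc2ccccc2)cc(OCc2ccccc2)c1 | intermediate
4 | [2,4-bis(benzyloxy)-6-(SEM-oxy)phenyl]lithium | [Li]c1c(OCOCC[Si](C)(C)C)cc(OCc2ccccc2)cc1OCc1ccccc1 | intermediate (not isolated)
5 | 2-[2,4-bis(benzyloxy)-6-(SEM-oxy)phenyl]ethan-1-ol | OCCc1c(OCOCC[Si](C)(C)C)cc(OCc2ccccc2)cc1OCc1ccccc1 | intermediate
6 | lithium 2-[4,6-bis(benzyloxy)-3-lithio-2-(SEM-oxy)phenyl]ethan-1-olate | [Li]OCCc1c(OCOCC[Si](C)(C)C)c([Li])c(OCc2ccccc2)cc1OCc1ccccc1 | intermediate (not isolated)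
7 | 2-[4,6-bis(benzyloxy)-3-bromo-2-(SEM-oxy)phenyl]ethan-1-ol | OCCc1c(OCOCC[Si](C)(C)C)c(Br)c(OCc2ccccc2)cc1OCc1ccccc1 | intermediate
8 | 2-[4,6-bis(benzyloxy)-3-bromo-2-(SEM-oxy)phenyl]acetic acid | OC(=O)Cc1c(OCOCC[Si](C)(C)C)c(Br)c(OCc2ccccc2)cc1OCc1ccccc1 | intermediate
9 | 5,7-bis(benzyloxy)-3-[4,6-bis(benzyloxy)-3-bromo-2-(SEM-oxy)phenyl]-2H-chromen-2-one | O=C1Oc2cc(OCc3ccccc3)cc(OCc3ccccc3)c2C=C1c1c(OCOCC[Si](C)(C)C)c(Br)c(OCc2ccccc2)cc1OCc1ccccc1 | intermediate
10 | 5,7-bis(benzyloxy)-3-[4,6-bis(benzyloxy)-3-bromo-2-(SEM-oxy)phenyl]-2H-chromen-2-ol (racemic) | OC1Oc2cc(OCc3ccccc3)cc(OCc3ccccc3)c2C=C1c1c(OCOCC[Si](C)(C)C)c(Br)c(OCc2ccccc2)cc1OCc1ccccc1 | intermediate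
11 | 4-bromo-1,2-bis(benzyloxy)benzene | Brc1ccc(OCc2ccccc2)c(OCc2ccccc2)c1 | starting material
12 | [3,4-bis(benzyloxy)phenyl]magnesium bromide | Br[Mg]c1ccc(OCc2ccccc2)c(OCc2ccccc2)c1 | intermediate (not isolated)
13 | (Z)-allylic alcohol, racemic at the carbinol: 3,5-bis(benzyloxy)-2-[(1Z)-2-[4,6-bis(benzyloxy)-3-bromo-2-(SEM-oxy)phenyl]-3-[3,4-bis(benzyloxy)phenyl]-3-hydroxyprop-1-en-1-yl]phenol | Oc1cc(OCc2ccccc2)cc(OCc2ccccc2)c1/C=C(/c1c(OCOCC[Si](C)(C)C)c(Br)c(OCc2ccccc2)cc1OCc1ccccc1)C(O)c1ccc(OCc2ccccc2)c(OCc2ccccc2)c1 | intermediate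
14 | (2S)-5,7-bis(benzyloxy)-2-[3,4-bis(benzyloxy)phenyl]-3-[4,6-bis(benzyloxy)-3-bromo-2-(SEM-oxy)phenyl]-2H-chromene | C[Si](C)(C)CCOCOc1c(Br)c(OCc2ccccc2)cc(OCc2ccccc2)c1C1=Cc2c(OCc3ccccc3)cc(OCc3ccccc3)cc2O[C@H]1c1ccc(OCc2ccccc2)c(OCc2ccccc2)c1 | intermediate
15 | C4 alkylborane of 14 (2,3-cis; boron at C4 trans to the C3 aryl group) | C[Si](C)(C)CCOCOc1c(Br)c(OCc2ccccc2)cc(OCc2ccccc2)c1[C@H]1[C@H](B)c2c(OCc3ccccc3)cc(OCc3ccccc3)cc2O[C@H]1c1ccc(OCc2ccccc2)c(OCc2ccccc2)c1 | intermediate (not isolated)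
16 | (2R,3S,4S)-5,7-bis(benzyloxy)-2-[3,4-bis(benzyloxy)phenyl]-3-[4,6-bis(benzyloxy)-3-bromo-2-(SEM-oxy)phenyl]chroman-4-ol | C[Si](C)(C)CCOCOc1c(Br)c(OCc2ccccc2)cc(OCc2ccccc2)c1[C@H]1[C@H](O)c2c(OCc3ccccc3)cc(OCc3ccccc3)cc2O[C@H]1c1ccc(OCc2ccccc2)c(OCc2ccccc2)c1 | intermediate
17 | (2R,3R,4S)-5,7-bis(benzyloxy)-2-[3,4-bis(benzyloxy)phenyl]-3-[4,6-bis(benzyloxy)-3-bromo-2-(SEM-oxy)phenyl]-4-(TBS-oxy)chromane | C[Si](C)(C)CCOCOc1c(Br)c(OCc2ccccc2)cc(OCc2ccccc2)c1[C@H]1[C@H](O[Si](C)(C)C(C)(C)C)c2c(OCc3ccccc3)cc(OCc3ccccc3)cc2O[C@H]1c1ccc(OCc2ccccc2)c(OCc2ccccc2)c1 | intermediate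
18 | aryllithium from 17 (lithium in place of bromine) | C[Si](C)(C)CCOCOc1c([Li])c(OCc2ccccc2)cc(OCc2ccccc2)c1[C@H]1[C@H](O[Si](C)(C)C(C)(C)C)c2c(OCc3ccccc3)cc(OCc3ccccc3)cc2O[C@H]1c1ccc(OCc2ccccc2)c(OCc2ccccc2)c1 | intermediate (not isolated)
19 | 1-{4,6-bis(benzyloxy)-3-[(2R,3R,4S)-5,7-bis(benzyloxy)-2-[3,4-bis(benzyloxy)phenyl]-4-(TBS-oxy)chroman-3-yl]-2-(SEM-oxy)phenyl}ethan-1-one | C[Si](C)(C)CCOCOc1c(C(C)=O)c(OCc2ccccc2)cc(OCc2ccccc2)c1[C@H]1[C@H](O[Si](C)(C)C(C)(C)C)c2c(OCc3ccccc3)cc(OCc3ccccc3)cc2O[C@H]1c1ccc(OCc2ccccc2)c(OCc2ccccc2)c1 | intermediate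
20 | 1-{4,6-bis(benzyloxy)-3-[(2R,3S,4S)-5,7-bis(benzyloxy)-2-[3,4-bis(benzyloxy)phenyl]-4-hydroxychroman-3-yl]-2-hydroxyphenyl}ethan-1-one | Oc1c(C(C)=O)c(OCc2ccccc2)cc(OCc2ccccc2)c1[C@H]1[C@H](O)c2c(OCc3ccccc3)cc(OCc3ccccc3)cc2O[C@H]1c1ccc(OCc2ccccc2)c(OCc2ccccc2)c1 | intermediate
21 | 4-(benzyloxy)benzaldehyde | O=Cc1ccc(OCc2ccccc2)cc1 | starting material
22 | (2E)-1-{4,6-bis(benzyloxy)-3-[(2R,3S,4S)-5,7-bis(benzyloxy)-2-[3,4-bis(benzyloxy)phenyl]-4-hydroxychroman-3-yl]-2-hydroxyphenyl}-3-[4-(benzyloxy)phenyl]prop-2-en-1-one | Oc1c(C(=O)/C=C/c2ccc(OCc3ccccc3)cc2)c(OCc2ccccc2)cc(OCc2ccccc2)c1[C@H]1[C@H](O)c2c(OCc3ccccc3)cc(OCc3ccccc3)cc2O[C@H]1c1ccc(OCc2ccccc2)c(OCc2ccccc2)c1 | intermediate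
23 | (2S)-5,7-bis(benzyloxy)-2-[4-(benzyloxy)phenyl]-8-[(2R,3S,4S)-5,7-bis(benzyloxy)-2-[3,4-bis(benzyloxy)phenyl]-4-hydroxychroman-3-yl]chroman-4-one | O=C1C[C@@H](c2ccc(OCc3ccccc3)cc2)Oc2c1c(OCc1ccccc1)cc(OCc1ccccc1)c2[C@H]1[C@H](O)c2c(OCc3ccccc3)cc(OCc3ccccc3)cc2O[C@H]1c1ccc(OCc2ccccc2)c(OCc2ccccc2)c1 | intermediate
24 | (2S)-5,7-bis(benzyloxy)-2-[4-(benzyloxy)phenyl]-8-[(2R,3R)-5,7-bis(benzyloxy)-2-[3,4-bis(benzyloxy)phenyl]-4-oxochroman-3-yl]chroman-4-one | O=C1C[C@@H](c2ccc(OCc3ccccc3)cc2)Oc2c1c(OCc1ccccc1)cc(OCc1ccccc1)c2[C@H]1C(=O)c2c(OCc3ccccc3)cc(OCc3ccccc3)cc2O[C@H]1c1ccc(OCc2ccccc2)c(OCc2ccccc2)c1 | intermediate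
25 | (2S)-8-[(2R,3R)-2-(3,4-dihydroxyphenyl)-5,7-dihydroxy-4-oxochroman-3-yl]-5,7-dihydroxy-2-(4-hydroxyphenyl)chroman-4-one | O=C1C[C@@H](c2ccc(O)cc2)Oc2c1c(O)cc(O)c2[C@H]1C(=O)c2c(O)cc(O)cc2O[C@H]1c1ccc(O)c(O)c1 | target

## Step count and least certain steps

Total step count: 17. Longest linear sequence: 16 steps (1 → 3 → 5 → 7 → 8 → 9 → 10 → 13 → 14 → 16 → 17 → 19 → 20 → 22 → 23 → 24 → 25); step 1 is the only branch.

**Step 9 (key step).** The cation is unusually stabilized by rings A and B, so closure may outrun tight ion pairing and the two faces of C2 may be poorly discriminated. Diol 13 may also close without the catalyst on stray acid during its isolation, and 14 may lose enantiomeric purity by re-ionization or light-induced ring opening. Fallback: set out from lactol 10 and return at 14. The lactol is converted with EtOH and pyridinium p-toluenesulfonate into 5,7-bis(benzyloxy)-3-[4,6-bis(benzyloxy)-3-bromo-2-(SEM-oxy)phenyl]-2-ethoxy-2H-chromene F1. Ring B is then added to C2 as diethyl [3,4-bis(benzyloxy)phenyl]boronate F2 (from Grignard reagent 12 and triethyl borate) under a tartaric acid-derived chiral diol with Yb(OTf)3. This known enantioselective boronate addition to chromene acetals forms the C2–aryl bond on a preformed ring C instead of O1–C2.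

**Step 15.** Discrimination of the two faces of the enone may be poor next to the bulky C8'' substituent, and the epimers may equilibrate by retro-oxa-Michael reaction on long exposure to the amine. Fallback: set out from 20 and return at 23. Ketone 20 is condensed with N,N-dimethylformamide dimethyl acetal to (2E)-1-{4,6-bis(benzyloxy)-3-[(2R,3S,4S)-5,7-bis(benzyloxy)-2-[3,4-bis(benzyloxy)phenyl]-4-hydroxychroman-3-yl]-2-hydroxyphenyl}-3-(dimethylamino)prop-2-en-1-one F3. With AcOH at rt this closes to 5,7-bis(benzyloxy)-8-[(2R,3S,4S)-5,7-bis(benzyloxy)-2-[3,4-bis(benzyloxy)phenyl]-4-hydroxychroman-3-yl]-4H-chromen-4-one F4. 4-(Benzyloxy)phenylboronic acid is then added 1,4 with [Rh(OH)(cod)]2 and a chiral diene ligand, an irreversible catalyst-controlled C–C bond formation that sets C2''.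

**Step 12.** The exchange may be incomplete, or the hindered aryllithium may be protonated by the alpha hydrogens of the amide instead of adding, returning the debrominated arene. Fallback: set out from 17 and return at 19. Stille coupling of 17 with tributyl(1-ethoxyvinyl)stannane (Pd(P(t-Bu)3)2, CsF, 1,4-dioxane, 90 °C) gives (2R,3R,4S)-5,7-bis(benzyloxy)-2-[3,4-bis(benzyloxy)phenyl]-3-[4,6-bis(benzyloxy)-3-(1-ethoxyethenyl)-2-(SEM-oxy)phenyl]-4-(TBS-oxy)chromane F5. Hydrolysis of the enol ether with aqueous oxalic acid on silica gives 19.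

**Step 4 (and step 3).** Lithiation may occur at the carbon between the two benzyloxy groups or at a benzylic OCH2 (followed by Wittig rearrangement), and the dianion may form incompletely. Fallback: set out from aldehyde 2 and return at acid 8.
- Bromination of 2 with N-bromosuccinimide ortho to the chelated hydroxyl gives 4,6-bis(benzyloxy)-3-bromo-2-hydroxybenzaldehyde F6.
- SEMCl and NaH give 4,6-bis(benzyloxy)-3-bromo-2-(SEM-oxy)benzaldehyde F7.
- Wittig reaction with Ph3P=CHOMe gives 1,5-bis(benzyloxy)-2-bromo-4-(2-methoxyethenyl)-3-(SEM-oxy)benzene F8 as an E/Z mixture.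
- Hydrolysis with cold aqueous formic acid gives 2-[4,6-bis(benzyloxy)-3-bromo-2-(SEM-oxy)phenyl]acetaldehyde F9.
- Pinnick oxidation (NaClO2, NaH2PO4, 2-methyl-2-butene) gives 8.

**Step 17.** C3 may enolize on the catalyst surface and drift to the trans epimer, the benzylic C2–O1 or C2''–O1'' bonds may be cleaved reductively, or some of the seven ethers may remain. Fallback: set out from 24 and return at 25 without a new intermediate, by non-reductive debenzylation with BCl3 and pentamethylbenzene as cation scavenger in CH2Cl2 at −78 °C.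

## Further compounds

F1 | step 9 | 5,7-bis(benzyloxy)-3-[4,6-bis(benzyloxy)-3-bromo-2-(SEM-oxy)phenyl]-2-ethoxy-2H-chromene (racemic) | CCOC1Oc2cc(OCc3ccccc3)cc(OCc3ccccc3)c2C=C1c1c(OCOCC[Si](C)(C)C)c(Br)c(OCc2ccccc2)cc1OCc1ccccc1
F2 | step 9 | diethyl [3,4-bis(benzyloxy)phenyl]boronate | CCOB(OCC)c1ccc(OCc2ccccc2)c(OCc2ccccc2)c1
F3 | step 15 | (2E)-1-{4,6-bis(benzyloxy)-3-[(2R,3S,4S)-5,7-bis(benzyloxy)-2-[3,4-bis(benzyloxy)phenyl]-4-hydroxychroman-3-yl]-2-hydroxyphenyl}-3-(dimethylamino)prop-2-en-1-one | Oc1c(C(=O)/C=C/N(C)C)c(OCc2ccccc2)cc(OCc2ccccc2)c1[C@H]1[C@H](O)c2c(OCc3ccccc3)cc(OCc3ccccc3)cc2O[C@H]1c1ccc(OCc2ccccc2)c(OCc2ccccc2)c1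
F4 | step 15 | 5,7-bis(benzyloxy)-8-[(2R,3S,4S)-5,7-bis(benzyloxy)-2-[3,4-bis(benzyloxy)phenyl]-4-hydroxychroman-3-yl]-4H-chromen-4-one | O=c1ccoc2c1c(OCc1ccccc1)cc(OCc1ccccc1)c2[C@H]1[C@H](O)c2c(OCc3ccccc3)cc(OCc3ccccc3)cc2O[C@H]1c1ccc(OCc2ccccc2)c(OCc2ccccc2)c1
F5 | step 12 | (2R,3R,4S)-5,7-bis(benzyloxy)-2-[3,4-bis(benzyloxy)phenyl]-3-[4,6-bis(benzyloxy)-3-(1-ethoxyethenyl)-2-(SEM-oxy)phenyl]-4-(TBS-oxy)chromane | C[Si](C)(C)CCOCOc1c(C(=C)OCC)c(OCc2ccccc2)cc(OCc2ccccc2)c1[C@H]1[C@H](O[Si](C)(C)C(C)(C)C)c2c(OCc3ccccc3)cc(OCc3ccccc3)cc2O[C@H]1c1ccc(OCc2ccccc2)c(OCc2ccccc2)c1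
F6 | step 4 | 4,6-bis(benzyloxy)-3-bromo-2-hydroxybenzaldehyde | O=Cc1c(O)c(Br)c(OCc2ccccc2)cc1OCc1ccccc1
F7 | step 4 | 4,6-bis(benzyloxy)-3-bromo-2-(SEM-oxy)benzaldehyde | O=Cc1c(OCOCC[Si](C)(C)C)c(Br)c(OCc2ccccc2)cc1OCc1ccccc1
F8 | step 4 | 1,5-bis(benzyloxy)-2-bromo-4-(2-methoxyethenyl)-3-(SEM-oxy)benzene (E/Z mixture) | COC=Cc1c(OCOCC[Si](C)(C)C)c(Br)c(OCc2ccccc2)cc1OCc1ccccc1
F9 | step 4 | 2-[4,6-bis(benzyloxy)-3-bromo-2-(SEM-oxy)phenyl]acetaldehyde | O=CCc1c(OCOCC[Si](C)(C)C)c(Br)c(OCc2ccccc2)cc1OCc1ccccc1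
F0 | step 17 | none | none
A1 | alternative 1 | (2R,3R,4S)-5,7-bis(benzyloxy)-2-[3,4-bis(benzyloxy)phenyl]-3-[4-(benzyloxy)-2,6-bis(SEM-oxy)phenyl]-4-(TBS-oxy)chromane | C[Si](C)(C)CCOCOc1cc(OCc2ccccc2)cc(OCOCC[Si](C)(C)C)c1[C@H]1[C@H](O[Si](C)(C)C(C)(C)C)c2c(OCc3ccccc3)cc(OCc3ccccc3)cc2O[C@H]1c1ccc(OCc2ccccc2)c(OCc2ccccc2)c1
A2 | alternative 2 | (2S)-5-(benzyloxy)-2-[4-(benzyloxy)phenyl]-8-[(2R,3R)-5,7-bis(benzyloxy)-2-[3,4-bis(benzyloxy)phenyl]-4-oxochroman-3-yl]-7-(TBS-oxy)chroman-4-one | O=C1C[C@@H](c2ccc(OCc3ccccc3)cc2)Oc2c1c(OCc3ccccc3)cc(O[Si](C)(C)C(C)(C)C)c2[C@H]1C(=O)c2c(OCc3ccccc3)cc(OCc3ccccc3)cc2O[C@H]1c1ccc(OCc3ccccc3)c(OCc3ccccc3)c1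
A3 | alternative 3 | 5,7-bis(benzyloxy)-2-[3,4-bis(benzyloxy)phenyl]-3-[2,4-bis(benzyloxy)-6-(methoxymethoxy)phenyl]-4H-chromen-4-one | COCOc1cc(OCc2ccccc2)cc(OCc2ccccc2)c1-c1c(-c2ccc(OCc3ccccc3)c(OCc3ccccc3)c2)oc2cc(OCc3ccccc3)cc(OCc3ccccc3)c2c1=O
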